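**Plan**

1. Chromene numbering of the target: O1, C2, C3, C4(=O), C4a, C5(OH), C6, C7(=O), C8, C8a. Retrosynthetic cuts, in order: C6–CH(Ph) (enal Michael addition, CHO later to CO2H); C4a–C5 of the carbocycle; C5–C6 (C-acylation of a methyl ketone enolate).
2. Then the pyranone bonds O1–C8a and C4–C4a (cyclodehydration of a δ-hydroxy β-diketone made by an aldol C–C bond), and last the two C8–CH2 bonds, back to acetylacetone.
3. Forward: acetylacetone is alkylated twice; one acetyl is reduced enzymatically (re-oxidised later), the other is built into the dihydropyranone ring; the carbocycle C4a–C5–C6–C7–C8–C8a is closed last; the phenylpropanoic acid arm is then added at C6.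
4. Enabling feature: the carbocycle is an enolised cyclohexane-1,3,5-trione (carbonyl-level C5, C7, C8a alternating with C4a, C6, C8). C4a is the nucleophilic α-carbon of the β-alkoxy enone O1–C8a=C4a–C4=O in the pyranone ring and is held 1,6 to an acyl ketene carbon (C5) through the quaternary C8, so a polyketide-type C-acylation closes the ring and fixes which oxygen belongs to the pyranone.
5. Stereochemistry: lavandulyl centre from (R)-lavandulol; C8 from ketoreductase desymmetrisation of the 2,2-dialkyl-1,3-diketone; cis-C2/C3 from an Evans syn aldol, retained in the cyclodehydration; benzylic centre from iminium catalysis with an (S)-diarylprolinol silyl ether.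

Key step: step 14

Assumption: (R)-(−)-lavandulol is taken as a purchasable natural enantiomer, and the ketoreductase of step 4 is the (S)-selective member of a commercial enzyme panel that reduces the acetyl group shown in 7.

**Step 1**
Reactants: 1 (R)-lavandulol
Product: 2 (R)-lavandulyl iodide
Conditions: I2, PPh3, imidazole, CH2Cl2, 0 °C to rt
Reagents that add atoms: iodine, II
Why: Appel-type iodination of the unhindered primary alcohol proceeds by SN2 at CH2 and leaves the adjacent stereocentre and both alkenes untouched.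

**Step 2**
Reactants: 2 (R)-lavandulyl iodide; 3 acetylacetone (3 equiv)
Product: 4 3-lavandulylpentane-2,4-dione
Conditions: K2CO3, acetone, reflux
Reagents that add atoms: none
Why: C-alkylation of the potassium enolate of acetylacetone with a primary iodide is a standard SN2 reaction, and the weakly basic enolate disfavours E2 elimination at the β-branched centre.

**Step 3**
Reactants: 4 3-lavandulylpentane-2,4-dione; 5 prenyl bromide
Product: 6 3-prenyl-3-lavandulylpentane-2,4-dione
Conditions: K2CO3, acetone, reflux
Reagents that add atoms: none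
Why: A second C-alkylation of the 3-monoalkyl 1,3-diketone with the reactive allylic bromide should give the 3,3-dialkyl dione, whose quaternary carbon is not yet a stereocentre because both acyl groups are acetyl.

**Step 4**
Reactants: 6 3-prenyl-3-lavandulylpentane-2,4-dione
Product: 7 (3R,4S)-hydroxy ketone
Conditions: ketoreductase ((S)-selective, NADPH-dependent), NADP+ (cat.), iPrOH, phosphate buffer pH 7.0, DMSO (10% v/v), 30 °C
Reagents that add atoms: none
Why: Enzymatic carbonyl reduction by a ketoreductase (alcohol dehydrogenase class), established for desymmetrising 2,2-disubstituted 1,3-diketones, delivers hydride to the Re face of one acetyl group only, the chiral active site telling the two diastereotopic acetyl groups apart by the different fit of the prenyl and lavandulyl chains, so that the quaternary centre (future C8) and the carbinol centre are set together.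

**Step 5**
Reactants: 7 (3R,4S)-hydroxy ketone
Product: 8 TMS ether of 7
Conditions: TMSCl, imidazole, CH2Cl2, 0 °C to rt
Reagents that add atoms: chlorotrimethylsilane, C[Si](C)(C)Cl
Why: Silylation masks the β-hydroxyl so that the later lithium enolate cannot undergo retro-aldol cleavage at the quaternary carbon.

**Step 6**
Reactants: 9 (4S)-4-benzyl-3-propanoyl-1,3-oxazolidin-2-one; 10 acetaldehyde
Product: 11 (2S,3R) syn aldol imide
Conditions: Bu2BOTf, iPr2NEt, CH2Cl2, 0 °C; MeCHO, −78 to 0 °C; then pH 7 buffer, MeOH, H2O2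
Reagents that add atoms: none
Why: Evans syn aldol reaction, in which the Z-boron enolate adds to acetaldehyde through a closed chair transition state whose facial sense is fixed by the (S)-benzyl auxiliary, setting both new centres (2S,3R).

**Step 7**
Reactants: 11 (2S,3R) syn aldol imide
Product: 12 TBS ether of 11
Conditions: TBSOTf, 2,6-lutidine, CH2Cl2, −78 to 0 °C
Reagents that add atoms: tert-butyldimethylsilyl trifluoromethanesulfonate, CC(C)(C)[Si](C)(C)OS(=O)(=O)C(F)(F)F
Why: Silyl triflate/lutidine silylation of the secondary alcohol is fast at low temperature and avoids retro-aldol of the adduct.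

**Step 8**
Reactants: 12 TBS ether of 11
Product: 13 (2R,3R)-3-(TBS-oxy)-2-methylbutan-1-ol
Conditions: LiBH4, MeOH (1 equiv), THF, 0 °C
Reagents that add atoms: none
Why: Reductive cleavage of the N-acyl oxazolidinone with LiBH4 should give the primary alcohol and the recoverable auxiliary without touching the silyl ether or the α-stereocentre.

**Step 9**
Reactants: 13 (2R,3R)-3-(TBS-oxy)-2-methylbutan-1-ol
Product: 14 (2S,3R)-3-(TBS-oxy)-2-methylbutanal
Conditions: Dess–Martin periodinane, NaHCO3, CH2Cl2, 0 °C to rt
Reagents that add atoms: none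
Why: Buffered Dess–Martin oxidation should give the configurationally labile α-methyl aldehyde without epimerisation, and it is used at once.

**Step 10**
Reactants: 8 TMS ether of 7; 14 (2S,3R)-3-(TBS-oxy)-2-methylbutanal
Product: 16 aldol diol (both C6 epimers), via silyl-protected aldol adduct 15 (not isolated)
Conditions: LiN(iPr)2, THF, −78 °C; 14, −78 °C; AcOH; then citric acid, MeOH, 0 °C
Reagents that add atoms: none
Why: Kinetic lithium enolate aldol addition, in which only the acetyl CH3 can be deprotonated (the other α-carbon is quaternary), the enolate adds to 14 at −78 °C faster than 14 can epimerise, the configuration of the new carbinol is irrelevant because it is oxidised in step 11, and the labile TMS ether is cleaved in the methanolic citric acid work-up while the secondary TBS ether stays.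

**Step 11**
Reactants: 16 aldol diol
Product: 17 triketone (β-diketone plus acetyl)
Conditions: Dess–Martin periodinane (3 equiv), NaHCO3, CH2Cl2, rt
Reagents that add atoms: none
Why: Dess–Martin oxidation, the standard method for turning β-hydroxy ketones into 1,3-diketones, oxidises both secondary alcohols, giving the β-diketone and regenerating the second acetyl group, and the quaternary centre cannot epimerise.

**Step 12**
Reactants: 17 triketone
Product: 19 (2R,3S)-dihydropyranone methyl ketone, via hydroxy diketone 18 (not isolated)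
Conditions: HF (48% aq.), MeCN, 0 °C to rt; then TsOH·H2O (cat.), CH2Cl2, rt
Reagents that add atoms: none
Why: Desilylation and acid-catalysed cyclodehydration of the δ-hydroxy β-diketone is the standard route to 2,3-dihydro-4H-pyran-4-ones, only the ketone next to the quaternary carbon lies 1,5 to the hydroxyl (which puts the ring oxygen on the future C8a), and no bond to either stereocentre is broken, so the syn aldol pattern becomes the cis-2,3-dimethyl pattern.

**Step 13**
Reactants: 19 (2R,3S)-dihydropyranone methyl ketone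
Product: 20 tert-butyl β-keto ester
Conditions: LiN(SiMe3)2 (2.1 equiv), THF, −78 °C; Boc2O, −78 °C; AcOH, −78 °C
Reagents that add atoms: di-tert-butyl dicarbonate, CC(C)(C)OC(=O)OC(=O)OC(C)(C)C
Why: C-Acylation of a kinetic lithium ketone enolate with a dicarbonate, in which the unhindered acetyl CH3 is deprotonated at −78 °C much faster than the tertiary C3–H of the vinylogous ester, so the β-keto ester should form without epimerisation of the cis-dimethyl pair, and the second equivalent of base holds the product as its enolate until the cold quench.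

**Step 14**
Reactants: 20 tert-butyl β-keto ester
Product: 22 (2R,3S,8S)-5-hydroxy-2,3-dimethyl-8-prenyl-8-lavandulyl-2,3-dihydro-4H-chromene-4,7(8H)-dione, via acyl ketene 21 (not isolated)
Conditions: toluene (0.005 M), 110 °C, N2 sweep
Reagents that add atoms: none
Why: Proposed new method: heating the tert-butyl β-keto ester expels tert-butanol from its enol form through a six-membered transition state and gives acyl ketene 21, whose sp carbon (future C5) is attacked by pyranone C5 (future C4a), the nucleophilic α-carbon of the β-alkoxy enone O1–C6=C5–C4=O, to give an oxocarbenium/enolate zwitterion that loses the C5 proton and tautomerises to the hydrogen-bonded enol 22. The closest known reaction types are the C–C bond formation of thermally generated acyl ketenes with enol ethers and enamines (the first bond of their hetero-[4+2] reactions), their intramolecular capture in polyketide-type cyclisations, and the Claisen closure of 3,5-dioxo esters to cyclohexane-1,3,5-triones; acylation of a β-alkoxy enone carbon by a ketene has no direct precedent. The carbocycle closes in a 6-exo-dig fashion with respect to the ketene C=O, with the enol ether double bond endocyclic to the new ring. No stereocentre is formed and none is touched, and because the medium is neutral the base-labile cis-2,3-dimethyl pair and the quaternary centre are safe. The step needs C- rather than O-acylation and attack by the pyranone carbon rather than by the side-chain alkenes: the ring oxygen and the pyranone carbonyl oxygen cannot give a stable ring (oxonium ion or eight-membered ring), closure to the hetero-[4+2] adduct would need a four-membered ring, and attack by the oxygen-substituted C5 gives a cation stabilised by the ring oxygen and then an enolised β-triketone that cannot revert, whereas the isolated alkenes would give unstabilised tertiary cations. High dilution and removal of tert-butanol should suppress ketene dimerisation and re-addition.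

**Step 15**
Reactants: 22 bicyclic enolised triketone; 23 (E)-cinnamaldehyde
Product: 24 (3S)-3-aryl-3-phenylpropanal (in equilibrium with its cyclic hemiacetals)
Conditions: (S)-α,α-diphenylprolinol trimethylsilyl ether (20 mol%), PhCO2H (20 mol%), CH2Cl2, rt
Reagents that add atoms: none
Why: Iminium-catalysed asymmetric Michael addition of a cyclic 1,3-dicarbonyl-type C–H acid to an enal, in which the only free nucleophilic carbon of the enolised triketone (C6) adds to the β-carbon of the (E)-iminium ion on its Si face, the face not shielded by the diphenyl(silyloxy)methyl group of the (S)-catalyst, setting the benzylic (S) centre under catalyst control.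

**Step 16**
Reactants: 24 (3S)-3-aryl-3-phenylpropanal
Product: 25 target acid
Conditions: NaClO2, NaH2PO4, 2-methyl-2-butene, t-BuOH/H2O, 0 °C to rt
Reagents that add atoms: sodium chlorite, [Na+].[O-]Cl=O
Why: Pinnick oxidation should convert the aldehyde into the acid under buffered, mildly acidic conditions that leave the enolised triketone, the alkenes (protected by the 2-methyl-2-butene scavenger) and all stereocentres untouched.

**Compound list**

1 | (R)-lavandulol, (2R)-5-methyl-2-(prop-1-en-2-yl)hex-4-en-1-ol | C=C(C)[C@@H](CC=C(C)C)CO | starting material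
2 | (R)-lavandulyl iodide, (3R)-3-(iodomethyl)-2,6-dimethylhepta-1,5-diene | C=C(C)[C@@H](CC=C(C)C)CI | intermediate
3 | acetylacetone (pentane-2,4-dione) | CC(=O)CC(C)=O | starting material
4 | 3-[(2S)-5-methyl-2-(prop-1-en-2-yl)hex-4-en-1-yl]pentane-2,4-dione | C=C(C)[C@@H](CC=C(C)C)CC(C(C)=O)C(C)=O | intermediate
5 | prenyl bromide (1-bromo-3-methylbut-2-ene) | CC(C)=CCBr | starting material
6 | 3-(3-methylbut-2-en-1-yl)-3-[(2S)-5-methyl-2-(prop-1-en-2-yl)hex-4-en-1-yl]pentane-2,4-dione | C=C(C)[C@@H](CC=C(C)C)CC(CC=C(C)C)(C(C)=O)C(C)=O | intermediate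
7 | (3R,4S)-4-hydroxy-3-(3-methylbut-2-en-1-yl)-3-[(2S)-5-methyl-2-(prop-1-en-2-yl)hex-4-en-1-yl]pentan-2-one | C=C(C)[C@@H](CC=C(C)C)C[C@](C(C)=O)(CC=C(C)C)[C@H](C)O | intermediate
8 | (3R,4S)-3-(3-methylbut-2-en-1-yl)-3-[(2S)-5-methyl-2-(prop-1-en-2-yl)hex-4-en-1-yl]-4-[(trimethylsilyl)oxy]pentan-2-one | C=C(C)[C@@H](CC=C(C)C)C[C@](C(C)=O)(CC=C(C)C)[C@H](C)O[Si](C)(C)C | intermediate
9 | (4S)-4-benzyl-3-propanoyl-1,3-oxazolidin-2-one | CCC(=O)N1[C@@H](Cc2ccccc2)COC1=O | starting material
10 | acetaldehyde | CC=O | starting material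
11 | (4S)-4-benzyl-3-[(2S,3R)-3-hydroxy-2-methylbutanoyl]-1,3-oxazolidin-2-one | O[C@H](C)[C@H](C)C(=O)N1[C@@H](Cc2ccccc2)COC1=O | intermediate
12 | (4S)-4-benzyl-3-[(2S,3R)-3-[(tert-butyldimethylsilyl)oxy]-2-methylbutanoyl]-1,3-oxazolidin-2-one | CC(C)(C)[Si](C)(C)O[C@H](C)[C@H](C)C(=O)N1[C@@H](Cc2ccccc2)COC1=O | intermediate
13 | (2R,3R)-3-[(tert-butyldimethylsilyl)oxy]-2-methylbutan-1-ol | CC(C)(C)[Si](C)(C)O[C@H](C)[C@H](C)CO | intermediate
14 | (2S,3R)-3-[(tert-butyldimethylsilyl)oxy]-2-methylbutanal | CC(C)(C)[Si](C)(C)O[C@H](C)[C@H](C)C=O | intermediate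
15 | (2S,3R,7R,8R)-8-[(tert-butyldimethylsilyl)oxy]-6-hydroxy-7-methyl-3-(3-methylbut-2-en-1-yl)-3-[(2S)-5-methyl-2-(prop-1-en-2-yl)hex-4-en-1-yl]-2-[(trimethylsilyl)oxy]nonan-4-one, both C6 epimers, formed as its lithium alkoxide | C=C(C)[C@@H](CC=C(C)C)C[C@](C(=O)CC(O)[C@@H](C)[C@@H](C)O[Si](C)(C)C(C)(C)C)(CC=C(C)C)[C@H](C)O[Si](C)(C)C | intermediate
16 | (2S,3R,7R,8R)-8-[(tert-butyldimethylsilyl)oxy]-2,6-dihydroxy-7-methyl-3-(3-methylbut-2-en-1-yl)-3-[(2S)-5-methyl-2-(prop-1-en-2-yl)hex-4-en-1-yl]nonan-4-one, both C6 epimers | C=C(C)[C@@H](CC=C(C)C)C[C@](C(=O)CC(O)[C@@H](C)[C@@H](C)O[Si](C)(C)C(C)(C)C)(CC=C(C)C)[C@H](C)O | intermediate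
17 | (3R,7S,8R)-8-[(tert-butyldimethylsilyl)oxy]-7-methyl-3-(3-methylbut-2-en-1-yl)-3-[(2S)-5-methyl-2-(prop-1-en-2-yl)hex-4-en-1-yl]nonane-2,4,6-trione | C=C(C)[C@@H](CC=C(C)C)C[C@](C(=O)CC(=O)[C@@H](C)[C@@H](C)O[Si](C)(C)C(C)(C)C)(CC=C(C)C)C(C)=O | intermediate
18 | (3R,7S,8R)-8-hydroxy-7-methyl-3-(3-methylbut-2-en-1-yl)-3-[(2S)-5-methyl-2-(prop-1-en-2-yl)hex-4-en-1-yl]nonane-2,4,6-trione (in equilibrium with its cyclic hemiketal) | C=C(C)[C@@H](CC=C(C)C)C[C@](C(=O)CC(=O)[C@@H](C)[C@@H](C)O)(CC=C(C)C)C(C)=O | intermediate
19 | (3S)-3-[(2R,3S)-2,3-dimethyl-4-oxo-3,4-dihydro-2H-pyran-6-yl]-6-methyl-3-[(2S)-5-methyl-2-(prop-1-en-2-yl)hex-4-en-1-yl]hept-5-en-2-one | C=C(C)[C@@H](CC=C(C)C)C[C@](C1=CC(=O)[C@@H](C)[C@@H](C)O1)(CC=C(C)C)C(C)=O | intermediate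
20 | tert-butyl (4S)-4-[(2R,3S)-2,3-dimethyl-4-oxo-3,4-dihydro-2H-pyran-6-yl]-7-methyl-4-[(2S)-5-methyl-2-(prop-1-en-2-yl)hex-4-en-1-yl]-3-oxooct-6-enoate | C=C(C)[C@@H](CC=C(C)C)C[C@](C1=CC(=O)[C@@H](C)[C@@H](C)O1)(CC=C(C)C)C(=O)CC(=O)OC(C)(C)C | intermediate
21 | (4S)-4-[(2R,3S)-2,3-dimethyl-4-oxo-3,4-dihydro-2H-pyran-6-yl]-7-methyl-4-[(2S)-5-methyl-2-(prop-1-en-2-yl)hex-4-en-1-yl]octa-1,6-diene-1,3-dione (acyl ketene) | C=C(C)[C@@H](CC=C(C)C)C[C@](C1=CC(=O)[C@@H](C)[C@@H](C)O1)(CC=C(C)C)C(=O)C=C=O | intermediate
22 | (2R,3S,8S)-5-hydroxy-2,3-dimethyl-8-(3-methylbut-2-en-1-yl)-8-[(2S)-5-methyl-2-(prop-1-en-2-yl)hex-4-en-1-yl]-2,3-dihydro-4H-chromene-4,7(8H)-dione | C=C(C)[C@@H](CC=C(C)C)C[C@]1(CC=C(C)C)C(=O)C=C(O)C2=C1O[C@H](C)[C@H](C)C2=O | intermediate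
23 | (E)-cinnamaldehyde | O=C/C=C/c1ccccc1 | starting material
24 | (3S)-3-[(2R,3S,8S)-5-hydroxy-2,3-dimethyl-8-(3-methylbut-2-en-1-yl)-8-[(2S)-5-methyl-2-(prop-1-en-2-yl)hex-4-en-1-yl]-4,7-dioxo-3,4,7,8-tetrahydro-2H-chromen-6-yl]-3-phenylpropanal | C=C(C)[C@@H](CC=C(C)C)C[C@]1(CC=C(C)C)C(=O)C([C@@H](CC=O)c2ccccc2)=C(O)C2=C1O[C@H](C)[C@H](C)C2=O | intermediate
25 | (3S)-3-[(2R,3S,8S)-5-hydroxy-2,3-dimethyl-8-(3-methylbut-2-en-1-yl)-8-[(2S)-5-methyl-2-(prop-1-en-2-yl)hex-4-en-1-yl]-4,7-dioxo-3,4,7,8-tetrahydro-2H-chromen-6-yl]-3-phenylpropanoic acid | C=C(C)[C@@H](CC=C(C)C)C[C@]1(CC=C(C)C)C(=O)C([C@@H](CC(=O)O)c2ccccc2)=C(O)C2=C1O[C@H](C)[C@H](C)C2=O | target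

**Step count and risks**

Total step count: 16. Longest linear sequence: 12 steps (steps 1–5 and 10–16, from (R)-lavandulol); steps 6–9 form the convergent aldehyde branch.

Steps most likely to fail:

Step 14. The acyl ketene may be consumed by ene or [2+2] reaction with the side-chain alkenes, or by dimerisation, faster than it acylates the weakly nucleophilic pyranone carbon. The fallback closes the ring from the other side with known chemistry and sets out from 19. Iodination at pyranone C5 (I2, pyridine, CH2Cl2) should give the 5-iodo pyranone F1. Carbonylation (PdCl2(PPh3)2 cat., CO 1 atm, MeOH, Et3N, DMF, 60 °C) should give the pyranone 5-carboxylic methyl ester F2. A Dieckmann-type Claisen condensation (LiN(SiMe3)2, THF, −78 to 0 °C), in which the methyl ketone enolate attacks the ester, comes back to the route at 22.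

Step 4. The enzyme may discriminate poorly between the two diastereotopic acetyl groups, or turn over the very lipophilic substrate slowly. The fallback gives up the desymmetrisation and sets out from 6. Statistical mono-enolisation (LiN(iPr)2, 1.0 equiv, THF, −78 °C) and addition to 14 should give the mono-aldol adduct F3 as a mixture of epimers at the quaternary carbon and at the carbinol. Dess–Martin oxidation comes back to the route at 17, now accompanied by its epimer at the quaternary carbon. The two are diastereomers because of the lavandulyl and propionate centres and are separated by chromatography after step 12, at the stage of 19.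

Step 15. Catalyst control may be eroded by a mismatched face preference of the chiral, hindered nucleophile, and turnover may be slow because the acidic triketone protonates the amine catalyst. The fallback sets out from 22 and uses a three-component Yonemitsu-type condensation with benzaldehyde and Meldrum's acid (L-proline cat., MeCN, rt). This should give the Meldrum's acid adduct F4 as both benzylic epimers. Hydrolysis and decarboxylation (pyridine/H2O, 90 °C) comes back to the route at 25, which is separated from its benzylic epimer by preparative HPLC.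

**Further compounds**

F1 | step 14 | (3S)-3-[(2R,3S)-5-iodo-2,3-dimethyl-4-oxo-3,4-dihydro-2H-pyran-6-yl]-6-methyl-3-[(2S)-5-methyl-2-(prop-1-en-2-yl)hex-4-en-1-yl]hept-5-en-2-one | C=C(C)[C@@H](CC=C(C)C)C[C@](C1=C(I)C(=O)[C@@H](C)[C@@H](C)O1)(CC=C(C)C)C(C)=O
F2 | step 14 | methyl (2R,3S)-2,3-dimethyl-6-[(3S)-6-methyl-3-[(2S)-5-methyl-2-(prop-1-en-2-yl)hex-4-en-1-yl]-2-oxohept-5-en-3-yl]-4-oxo-3,4-dihydro-2H-pyran-5-carboxylate | C=C(C)[C@@H](CC=C(C)C)C[C@](C1=C(C(=O)OC)C(=O)[C@@H](C)[C@@H](C)O1)(CC=C(C)C)C(C)=O
F3 | step 4 | (7R,8R)-8-[(tert-butyldimethylsilyl)oxy]-6-hydroxy-7-methyl-3-(3-methylbut-2-en-1-yl)-3-[(2S)-5-methyl-2-(prop-1-en-2-yl)hex-4-en-1-yl]nonane-2,4-dione, epimers at C3 and C6 | C=C(C)[C@@H](CC=C(C)C)CC(CC=C(C)C)(C(C)=O)C(=O)CC(O)[C@@H](C)[C@@H](C)O[Si](C)(C)C(C)(C)C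
F4 | step 15 | 5-{[(2R,3S,8S)-5-hydroxy-2,3-dimethyl-8-(3-methylbut-2-en-1-yl)-8-[(2S)-5-methyl-2-(prop-1-en-2-yl)hex-4-en-1-yl]-4,7-dioxo-3,4,7,8-tetrahydro-2H-chromen-6-yl](phenyl)methyl}-2,2-dimethyl-1,3-dioxane-4,6-dione, both benzylic epimers | C=C(C)[C@@H](CC=C(C)C)C[C@]1(CC=C(C)C)C(=O)C(C(C3C(=O)OC(C)(C)OC3=O)c3ccccc3)=C(O)C2=C1O[C@H](C)[C@H](C)C2=O
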